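**Retrosynthetic overview**

1. The only ring of the target, the 28-membered depsi-lactam, is closed last (before deprotection) by a Passerini three-component macrocyclisation of an ω-isocyano acid with butanal. The isocyanide carbon acts as a carbamoyl-anion equivalent and attacks the aldehyde carbon (C1′–C2′ bond); the same step makes the ester and the amide.
2. The open chain is cut at C17–C18 (B-alkyl Suzuki) and C15–C16 (Suzuki) around a 2-bromo-3-iodoallyl silyl ether that carries C16, C17 and the CH2OH carbon and fixes the diene geometry.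
3. East part C18–C24: 2-deoxy-D-ribose supplies C19–C23 (C20, C21); nitromethane (Henry reaction) adds C24 with the nitrogen and sets C23; nitro → amine → formamide → isocyanide.
4. West part C1–C15: desymmetrised meso-2,4-dimethylglutaric anhydride (C2, C4), 4-bromobutanoyl chloride (C6–C9 ketone), copper-catalysed SN2′ ethylation (C13), joined by Grignard acylation and an alkyl–alkyl Negishi coupling.
5. Ring order: the dioxolane (protecting ring) first, the macrocycle last; no other ring is made.

Numbering: C1–C24 run along the long chain from the ester carbonyl (C1) to the CH2N carbon (C24); C1′–C5′ is the 2-hydroxypentanoyl unit.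

Assumption: the hand of each chiral catalyst or ligand (steps 5, 12, 20) is taken to be the one that gives the drawn configuration; both hands are commercial, so the sense is confirmed on the first run and the antipode used if needed. For step 1, both pseudoenantiomeric catalysts are commercial and the sense of induction is to be established on the first run.

**Route**

Step 1
Reactants: 1 meso-2,4-dimethylglutaric anhydride
Product: 2 (2R,4S)-5-methoxy-2,4-dimethyl-5-oxopentanoic acid
Conditions: MeOH (10 equiv), (DHQ)2AQN or (DHQD)2AQN (10 mol %, the one that delivers the drawn configuration), Et2O, −40 °C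
Reagents that add atoms: methanol (SMILES: CO)
Why: enantioselective alcoholysis (desymmetrisation) of a meso anhydride by a modified cinchona alkaloid picks one enantiotopic carbonyl, so the syn-dimethyl pair (future C2 at the ester end, future C4 at the acid end) is set in one step from an achiral compound.

Step 2
Reactants: 2 (2R,4S)-5-methoxy-2,4-dimethyl-5-oxopentanoic acid
Product: 3 methyl (2S,4R)-5-hydroxy-2,4-dimethylpentanoate
Conditions: BH3·SMe2 (1.1 equiv), THF, −10 to 0 °C; aqueous work-up
Reagents that add atoms: none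
Why: borane reduces a carboxylic acid far faster than a methyl ester (chemoselective acid reduction), so the acid carbon becomes the future C5 CH2OH without touching either stereocentre, and 3 is used cold and at once to forestall lactonisation.

Step 3
Reactants: 3 methyl (2S,4R)-5-hydroxy-2,4-dimethylpentanoate
Product: 4 methyl (2S,4R)-5-iodo-2,4-dimethylpentanoate
Conditions: I2, PPh3, imidazole, CH2Cl2, 0 °C
Reagents that add atoms: iodine (SMILES: II)
Why: Appel-type iodination of the primary alcohol proceeds by SN2 at the CH2 carbon, so the neighbouring stereocentre is untouched.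

Step 4
Reactants: 5 5-bromopent-1-ene; 6 (E)-1,4-dibromobut-2-ene
Product: 7 (E)-1,6-dibromohex-2-ene
Conditions: 6 (3 equiv), Hoveyda–Grubbs second-generation catalyst (2 mol %), CH2Cl2, 40 °C
Reagents that add atoms: none
Why: olefin cross-metathesis of a terminal alkene with an excess of the symmetrical allylic dibromide gives the E allylic bromide (thermodynamic E selectivity) and leaves the primary alkyl bromide alone.

Step 5
Reactants: 7 (E)-1,6-dibromohex-2-ene
Product: 8 (R)-6-bromo-3-ethylhex-1-ene
Conditions: EtMgBr (1.2 equiv), CuBr·SMe2 (1 mol %), (R,Rp)-Taniaphos (1.2 mol %), CH2Cl2, −75 °C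
Reagents that add atoms: ethylmagnesium bromide (SMILES: CC[Mg]Br)
Why: copper-catalysed asymmetric allylic alkylation, in which the ethylcopper–ferrocenyl diphosphine complex attacks the allylic bromide in SN2′ fashion with high branched selectivity and creates C13 (R) by catalyst control, while the unactivated primary bromide is inert at −75 °C.

Step 6
Reactants: 8 (R)-6-bromo-3-ethylhex-1-ene; 9 4-bromobutanoyl chloride
Product: 11 (R)-1-bromo-8-ethyldec-9-en-4-one, via Grignard reagent 10 (not isolated)
Conditions: Mg, THF, 0 °C to rt; then 9 (1.0 equiv), Fe(acac)3 (3 mol %), THF, −78 °C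
Reagents that add atoms: none
Why: magnesium insertion gives the primary Grignard reagent, whose iron-catalysed acylation by the acid chloride at −78 °C is much faster than attack on the ketone formed or on the alkyl bromide, so the C9 ketone is installed without over-addition.

Step 7
Reactants: 4 methyl (2S,4R)-5-iodo-2,4-dimethylpentanoate; 11 (R)-1-bromo-8-ethyldec-9-en-4-one
Product: 13 methyl (2S,4S,13R)-13-ethyl-2,4-dimethyl-9-oxopentadec-14-enoate, via alkylzinc iodide 12 (not isolated)
Conditions: Zn dust (I2-activated), THF, 40 °C; then 11, Pd2(dba)3 (2 mol %), PCyp3 (8 mol %), N-methylimidazole (1.2 equiv), THF/NMP 2:1, 80 °C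
Reagents that add atoms: none
Why: zinc insertion into the primary iodide gives an ester-tolerant alkylzinc reagent, and palladium/trialkylphosphine-catalysed alkyl–alkyl Negishi coupling with the unbranched primary bromide forms the C5–C6 bond; organozinc reagents add to neither the ketone nor the ester and no stereocentre is involved.

Step 8
Reactants: 13 methyl (2S,4S,13R)-13-ethyl-2,4-dimethyl-9-oxopentadec-14-enoate; 14 vinylboronic acid pinacol ester
Product: 15 methyl (2S,4S,13R,14E)-13-ethyl-2,4-dimethyl-9-oxo-15-(4,4,5,5-tetramethyl-1,3,2-dioxaborolan-2-yl)pentadec-14-enoate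
Conditions: 14 (3 equiv), second-generation Grubbs catalyst (5 mol %), CH2Cl2, 40 °C
Reagents that add atoms: none
Why: olefin cross-metathesis of the terminal alkene with the vinylboronic ester gives the E-alkenylboronate (sterically driven E selectivity next to the branched C13) and tolerates ketone and ester.

Step 9
Reactants: 16 tert-butyldimethyl(prop-2-yn-1-yloxy)silane
Product: 17 (E)-[(2-bromo-3-iodoprop-2-en-1-yl)oxy](tert-butyl)dimethylsilane
Conditions: IBr (1.05 equiv), CH2Cl2, −78 to −20 °C, dark
Reagents that add atoms: iodine monobromide (SMILES: BrI)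
Why: electrophilic anti addition of IBr to the terminal alkyne puts iodine on the terminal carbon and bromide on the internal one (Markovnikov opening of the iodonium ion), so iodine (later replaced by C15) is cis to the CH2O group and trans to bromine (later replaced by C18).

Step 10
Reactants: 15 the E-alkenylboronate; 17 (E)-[(2-bromo-3-iodoprop-2-en-1-yl)oxy](tert-butyl)dimethylsilane
Product: 18 methyl (2S,4S,13R,14E,16E)-17-bromo-18-[(tert-butyldimethylsilyl)oxy]-13-ethyl-2,4-dimethyl-9-oxooctadeca-14,16-dienoate
Conditions: PdCl2(dppf) (5 mol %), K3PO4 (3 M aq), THF/DMF, rt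
Reagents that add atoms: none
Why: Suzuki–Miyaura coupling takes place selectively at the C–I bond (oxidative addition is much faster there than at the hindered internal C–Br bond) with retention at both partners, giving the 14E diene with the C17 bromide kept for the next coupling.

Step 11
Reactants: 19 2-deoxy-D-ribose
Product: 20 2-deoxy-3,4-O-isopropylidene-D-erythro-pentopyranose (anomer mixture)
Conditions: 2-methoxypropene, PPTS (cat.), EtOAc, 0 °C to rt
Reagents that add atoms: 2-methoxypropene (SMILES: COC(C)=C)
Why: kinetic acetonide formation with an enol ether under mild acid catalysis captures the cis-3,4-diol of the pyranose form and leaves the anomeric hydroxyl (the masked aldehyde) free.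

Step 12
Reactants: 20 2-deoxy-3,4-O-isopropylidene-D-erythro-pentopyranose; 21 nitromethane
Product: 22 (S)-1-[(4S,5R)-5-(hydroxymethyl)-2,2-dimethyl-1,3-dioxolan-4-yl]-3-nitropropan-2-ol
Conditions: 21 (10 equiv), Cu(OAc)2·H2O (10 mol %), inda-box bis(oxazoline) ligand (11 mol %), EtOH, rt
Reagents that add atoms: none
Why: asymmetric Henry (nitroaldol) reaction, in which the lactol opens to the hydroxy aldehyde and the copper nitronate (an aminomethyl-carbanion equivalent) adds to the carbonyl carbon inside the chiral bis(oxazoline) pocket, which sets C23 (S) by catalyst control; the epimers are separable diastereomers and the minor one can be recycled by retro-Henry equilibration.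

Step 13
Reactants: 22 the nitro diol
Product: 24 N-{(S)-2-hydroxy-3-[(4S,5R)-5-(hydroxymethyl)-2,2-dimethyl-1,3-dioxolan-4-yl]propyl}formamide, via amine 23 (not isolated)
Conditions: H2 (3 bar), Raney Ni (neutral), MeOH, rt; filter; then HCO2Et, 60 °C
Reagents that add atoms: ethyl formate (SMILES: CCOC=O)
Why: catalytic hydrogenation reduces the aliphatic nitro group to the primary amine, which ethyl formate N-formylates selectively over the hydroxyls (ester aminolysis), so the formamide serves both as protecting group and as isocyanide precursor.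

Step 14
Reactants: 24 the formamide diol
Product: 26 N-{(S)-3-[(4S,5R)-5-(hydroxymethyl)-2,2-dimethyl-1,3-dioxolan-4-yl]-2-[(triethylsilyl)oxy]propyl}formamide, via bis-TES ether 25 (not isolated)
Conditions: TESCl (2.5 equiv), imidazole (3 equiv), CH2Cl2, 0 °C to rt; then MeOH, PPTS (1 equiv), 0 °C, same flask
Reagents that add atoms: chlorotriethylsilane (SMILES: CC[Si](Cl)(CC)CC)
Why: exhaustive silylation followed by selective acid-catalysed methanolysis of the much more labile primary triethylsilyl ether leaves only the secondary C23 hydroxyl protected, and the cis-dioxolane survives brief pyridinium acid at 0 °C.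

Step 15
Reactants: 26 the mono-TES alcohol
Product: 27 N-{(S)-3-[(4S,5S)-5-formyl-2,2-dimethyl-1,3-dioxolan-4-yl]-2-[(triethylsilyl)oxy]propyl}formamide
Conditions: Dess–Martin periodinane, CH2Cl2, 0 °C to rt
Reagents that add atoms: none
Why: Dess–Martin oxidation gives the aldehyde under non-basic conditions that do not epimerise the α-alkoxy centre or dehydrate the formamide (activated-DMSO oxidants are avoided for that reason).

Step 16
Reactants: 27 the aldehyde
Product: 28 N-{(S)-3-[(4S,5R)-2,2-dimethyl-5-vinyl-1,3-dioxolan-4-yl]-2-[(triethylsilyl)oxy]propyl}formamide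
Conditions: Ph3PCH3Br (3 equiv), KHMDS (2.9 equiv), THF, −78 to 0 °C
Reagents that add atoms: methyltriphenylphosphonium bromide (SMILES: C[P+](c1ccccc1)(c1ccccc1)c1ccccc1.[Br-])
Why: Wittig methylenation with the salt-free ylide at low temperature gives the terminal vinyl group (C18=C19); the extra ylide covers deprotonation of the formamide N–H and the cold conditions avoid epimerising C20.

Step 17
Reactants: 28 the vinyl dioxolane; 18 the bromodiene
Product: 30 methyl (2S,4S,13R,14E,16Z)-17-{[(tert-butyldimethylsilyl)oxy]methyl}-19-[(4R,5S)-5-{(2S)-3-formamido-2-[(triethylsilyl)oxy]propyl}-2,2-dimethyl-1,3-dioxolan-4-yl]-13-ethyl-2,4-dimethyl-9-oxononadeca-14,16-dienoate, via alkyl-9-BBN borane 29 (not isolated)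
Conditions: 9-BBN (1.6 equiv), THF, 0 °C to rt; then K3PO4 (3 M aq), 18, PdCl2(dppf) (10 mol %), AsPh3 (10 mol %), DMF, 45 °C
Reagents that add atoms: none
Why: anti-Markovnikov hydroboration of the terminal vinyl group with 9-BBN followed by B-alkyl Suzuki–Miyaura coupling with the vinyl bromide forms C17–C18 with retention of alkene geometry, which completes the 14E,16Z diene with CH2O cis to C15 (the aqueous base destroys excess B–H before the ketone-bearing partner is added).

Step 18
Reactants: 30 the seco formamide ester
Product: 31 the isocyanide methyl ester (30 with C24–N≡C in place of C24–NHCHO)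
Conditions: POCl3 (1.2 equiv), Et3N (5 equiv), CH2Cl2, −30 to 0 °C
Reagents that add atoms: none
Why: dehydration of the secondary formamide with POCl3 and triethylamine (standard isocyanide synthesis) runs under cold, basic conditions that spare silyl ethers, acetonide, ketone, ester and diene, and it is placed after the last palladium step because isocyanides bind palladium.

Step 19
Reactants: 31 the isocyanide methyl ester
Product: 32 the ω-isocyano carboxylic acid (31 with C1 CO2H)
Conditions: LiOH (3 equiv), THF/MeOH/H2O, rt; then NaH2PO4 (aq) to pH 5–6, 0 °C; used at once as a cold dilute solution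
Reagents that add atoms: lithium hydroxide (SMILES: [Li+].[OH-])
Why: saponification of the methyl ester is compatible with the base-stable isocyanide and the silyl ethers and does not epimerise C2 at room temperature, and the buffered work-up avoids acid hydrolysis of the isocyanide.

Step 20
Reactants: 32 the ω-isocyano carboxylic acid; 33 butanal
Product: 34 the protected macrocycle (target with C17 CH2OTBS, C20/C21 acetonide and C23 OTES)
Conditions: 33 (50 equiv), (R)-TRIP chiral phosphoric acid (0.5 equiv, recovered), CHCl3, rt; 32 added by syringe pump over 24 h to a final 2 mM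
Reagents that add atoms: none
Why: Proposed new method: a chiral-phosphoric-acid-catalysed Passerini three-component macrocyclisation, in which the isocyanide carbon (a carbamoyl-anion equivalent, i.e. an acyl carbon used with reversed polarity) attacks the acid-activated carbonyl carbon of butanal inside the chiral hydrogen-bonded pocket and so sets C2′ (S), the nitrilium ion is trapped by the tethered carboxylate (27-membered cyclic imidate) and Mumm acyl transfer gives the 28-membered α-acyloxy amide, with aldehyde and catalyst kept in large excess over the slowly added isocyano acid so that the catalysed ring closure outruns oligomerisation and the uncatalysed background reaction; the closest known reaction types are the chiral-phosphoric-acid-catalysed enantioselective intermolecular Passerini reaction and the racemic Passerini macrocyclisation of ω-isocyano carboxylic acids.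

Step 21
Reactants: 34 the protected macrocycle
Product: 35 CNP0523849.1 (target)
Conditions: HF (48% aq), MeCN, 0 °C to rt
Reagents that add atoms: none
Why: aqueous HF cleaves both silyl ethers (fluoride-assisted Si–O cleavage) and, as a mild aqueous acid, hydrolyses the cis-dioxolane, while the macrolactone, amide, ketone and dienyl carbinol are stable under these conditions.

**Compound list**

1 | meso-2,4-dimethylglutaric anhydride [(3R,5S)-3,5-dimethyldihydro-2H-pyran-2,6(3H)-dione] | C[C@H]1C[C@@H](C)C(=O)OC1=O | starting material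
2 | (2R,4S)-5-methoxy-2,4-dimethyl-5-oxopentanoic acid | COC(=O)[C@@H](C)C[C@@H](C)C(=O)O | intermediate
3 | methyl (2S,4R)-5-hydroxy-2,4-dimethylpentanoate | COC(=O)[C@@H](C)C[C@@H](C)CO | intermediate
4 | methyl (2S,4R)-5-iodo-2,4-dimethylpentanoate | COC(=O)[C@@H](C)C[C@@H](C)CI | intermediate
5 | 5-bromopent-1-ene | C=CCCCBr | starting material
6 | (E)-1,4-dibromobut-2-ene | BrC/C=C/CBr | starting material
7 | (E)-1,6-dibromohex-2-ene | BrC/C=C/CCCBr | intermediate
8 | (R)-6-bromo-3-ethylhex-1-ene | BrCCC[C@@H](CC)C=C | intermediate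
9 | 4-bromobutanoyl chloride | ClC(=O)CCCBr | starting material
10 | [(4R)-4-ethylhex-5-en-1-yl]magnesium bromide | Br[Mg]CCC[C@@H](CC)C=C | intermediate (not isolated)
11 | (R)-1-bromo-8-ethyldec-9-en-4-one | BrCCCC(=O)CCC[C@@H](CC)C=C | intermediate
12 | [(2R,4S)-5-methoxy-2,4-dimethyl-5-oxopentyl]zinc iodide | COC(=O)[C@@H](C)C[C@@H](C)C[Zn]I | intermediate (not isolated)
13 | methyl (2S,4S,13R)-13-ethyl-2,4-dimethyl-9-oxopentadec-14-enoate | COC(=O)[C@@H](C)C[C@@H](C)CCCCC(=O)CCC[C@@H](CC)C=C | intermediate
14 | vinylboronic acid pinacol ester (4,4,5,5-tetramethyl-2-vinyl-1,3,2-dioxaborolane) | C=CB1OC(C)(C)C(C)(C)O1 | starting material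
15 | methyl (2S,4S,13R,14E)-13-ethyl-2,4-dimethyl-9-oxo-15-(4,4,5,5-tetramethyl-1,3,2-dioxaborolan-2-yl)pentadec-14-enoate | COC(=O)[C@@H](C)C[C@@H](C)CCCCC(=O)CCC[C@@H](CC)/C=C/B1OC(C)(C)C(C)(C)O1 | intermediate
16 | tert-butyldimethyl(prop-2-yn-1-yloxy)silane | C#CCO[Si](C)(C)C(C)(C)C | starting material
17 | (E)-[(2-bromo-3-iodoprop-2-en-1-yl)oxy](tert-butyl)dimethylsilane | I/C=C(/Br)CO[Si](C)(C)C(C)(C)C | intermediate
18 | methyl (2S,4S,13R,14E,16E)-17-bromo-18-[(tert-butyldimethylsilyl)oxy]-13-ethyl-2,4-dimethyl-9-oxooctadeca-14,16-dienoate | COC(=O)[C@@H](C)C[C@@H](C)CCCCC(=O)CCC[C@@H](CC)/C=C/C=C(\CO[Si](C)(C)C(C)(C)C)Br | intermediate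
19 | 2-deoxy-D-ribose (pyranose form drawn) | O1C[C@@H](O)[C@@H](O)CC1O | starting material
20 | 2-deoxy-3,4-O-isopropylidene-D-erythro-pentopyranose | O1C[C@H]2OC(C)(C)O[C@H]2CC1O | intermediate
21 | nitromethane | C[N+](=O)[O-] | starting material
22 | (S)-1-[(4S,5R)-5-(hydroxymethyl)-2,2-dimethyl-1,3-dioxolan-4-yl]-3-nitropropan-2-ol | OC[C@H]1OC(C)(C)O[C@H]1C[C@H](O)C[N+](=O)[O-] | intermediate
23 | (S)-1-amino-3-[(4S,5R)-5-(hydroxymethyl)-2,2-dimethyl-1,3-dioxolan-4-yl]propan-2-ol | OC[C@H]1OC(C)(C)O[C@H]1C[C@H](O)CN | intermediate (not isolated)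
24 | N-{(S)-2-hydroxy-3-[(4S,5R)-5-(hydroxymethyl)-2,2-dimethyl-1,3-dioxolan-4-yl]propyl}formamide | OC[C@H]1OC(C)(C)O[C@H]1C[C@H](O)CNC=O | intermediate
25 | bis-TES ether of 24 (C19 and C23 O-triethylsilyl) | CC[Si](CC)(CC)OC[C@H]1OC(C)(C)O[C@H]1C[C@H](O[Si](CC)(CC)CC)CNC=O | intermediate (not isolated)
26 | N-{(S)-3-[(4S,5R)-5-(hydroxymethyl)-2,2-dimethyl-1,3-dioxolan-4-yl]-2-[(triethylsilyl)oxy]propyl}formamide | OC[C@H]1OC(C)(C)O[C@H]1C[C@H](O[Si](CC)(CC)CC)CNC=O | intermediate
27 | N-{(S)-3-[(4S,5S)-5-formyl-2,2-dimethyl-1,3-dioxolan-4-yl]-2-[(triethylsilyl)oxy]propyl}formamide | O=C[C@H]1OC(C)(C)O[C@H]1C[C@H](O[Si](CC)(CC)CC)CNC=O | intermediate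
28 | N-{(S)-3-[(4S,5R)-2,2-dimethyl-5-vinyl-1,3-dioxolan-4-yl]-2-[(triethylsilyl)oxy]propyl}formamide | C=C[C@H]1OC(C)(C)O[C@H]1C[C@H](O[Si](CC)(CC)CC)CNC=O | intermediate
29 | B-alkyl-9-BBN from 28 (boron on C18) | C(CB1C2CCCC1CCC2)[C@H]1OC(C)(C)O[C@H]1C[C@H](O[Si](CC)(CC)CC)CNC=O | intermediate (not isolated)
30 | methyl (2S,4S,13R,14E,16Z)-17-{[(tert-butyldimethylsilyl)oxy]methyl}-19-[(4R,5S)-5-{(2S)-3-formamido-2-[(triethylsilyl)oxy]propyl}-2,2-dimethyl-1,3-dioxolan-4-yl]-13-ethyl-2,4-dimethyl-9-oxononadeca-14,16-dienoate | COC(=O)[C@@H](C)C[C@@H](C)CCCCC(=O)CCC[C@@H](CC)/C=C/C=C(\CO[Si](C)(C)C(C)(C)C)CC[C@H]1OC(C)(C)O[C@H]1C[C@H](O[Si](CC)(CC)CC)CNC=O | intermediate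
31 | isocyanide methyl ester (30 with (2S)-3-isocyano-2-[(triethylsilyl)oxy]propyl in place of the formamido chain end) | COC(=O)[C@@H](C)C[C@@H](C)CCCCC(=O)CCC[C@@H](CC)/C=C/C=C(\CO[Si](C)(C)C(C)(C)C)CC[C@H]1OC(C)(C)O[C@H]1C[C@H](O[Si](CC)(CC)CC)C[N+]#[C-] | intermediate
32 | ω-isocyano carboxylic acid (31 with C1 CO2H) | OC(=O)[C@@H](C)C[C@@H](C)CCCCC(=O)CCC[C@@H](CC)/C=C/C=C(\CO[Si](C)(C)C(C)(C)C)CC[C@H]1OC(C)(C)O[C@H]1C[C@H](O[Si](CC)(CC)CC)C[N+]#[C-] | intermediate
33 | butanal | CCCC=O | starting material
34 | protected macrocycle (35 with C17 CH2OTBS, C20/C21 O-isopropylidene, C23 OTES) | CCC[C@@H]1OC(=O)[C@@H](C)C[C@@H](C)CCCCC(=O)CCC[C@@H](CC)/C=C/C=C(\CO[Si](C)(C)C(C)(C)C)CC[C@H]2OC(C)(C)O[C@H]2C[C@H](O[Si](CC)(CC)CC)CNC1=O | intermediate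
35 | CNP0523849.1, the 28-membered depsi-lactam (2′S,2S,4S,13R,14E,16Z,20R,21S,23S) | CCC[C@@H]1OC(=O)[C@@H](C)C[C@@H](C)CCCCC(=O)CCC[C@@H](CC)/C=C/C=C(\CO)CC[C@@H](O)[C@@H](O)C[C@H](O)CNC1=O | target

**Step count**

Total step count: 21.
Longest linear sequence: 11 steps (steps 11–21 from 19; the lines from 5/6 and from 1 are equally long).

**Three steps most likely to fail**

1. Step 20 (Passerini macrocyclisation). Ring closure against oligomerisation and catalyst control at C2′ are both untested on a substrate of this size. The fallback sets out from 31 and comes back at 34. Compound 31, butanal (33) and chloroacetic acid are combined at normal concentration (0.2 M, same chiral phosphoric acid) in an intermolecular Passerini reaction to give the chloroacetoxy amide F1, whose C2′ epimers can be separated. LiOH then removes the chloroacetate and the methyl ester in one operation to give the hydroxy amide seco acid F2. The ring is closed through the ester bond instead, by Shiina macrolactonisation (2-methyl-6-nitrobenzoic anhydride, DMAP, toluene, high dilution), which gives 34. The isocyanide-based C1′–C2′ bond formation is kept; only the ring-closing event changes.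

2. Step 12 (Henry reaction on a lactol). Catalyst control at C23 has to override a chiral, hydroxyl-bearing substrate that is mostly in its closed form. The fallback sets out from 20 and comes back at 23. Wittig methylenation of lactol 20 (Ph3PCH3Br, KHMDS) gives the alkenol F3. Epoxidation with mCPBA gives both C23 epimers, and hydrolytic kinetic resolution with (S,S)-(salen)Co(OAc) and 0.55 equiv of water leaves the (S)-epoxide F4. Ammonia in methanol opens F4 at the terminal carbon to give amine 23, which is formylated as in step 13.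

3. Step 7 (alkyl–alkyl Negishi coupling). A β-branched alkylzinc reagent has to couple with a γ-bromo ketone without β-hydride elimination or cyclopropane formation. The fallback sets out from 3 and comes back at 13. Dess–Martin oxidation of 3 gives the aldehyde F5. Wittig reaction with the ylide from (3-carboxypropyl)triphenylphosphonium bromide (NaHMDS) gives the Z-enoic acid F6, and hydrogenation (H2, Pd/C) gives the saturated acid F7. Oxalyl chloride gives the acid chloride F8, which acylates Grignard reagent 10 (Fe(acac)3, −78 °C) to give 13 directly, so that 9, 11 and 12 are not needed.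

**Further compounds**

F1 | step 20 | Passerini adduct of 31 with butanal and chloroacetic acid: C24 N-[(2S)-2-(chloroacetoxy)pentanoyl] amide, C1 methyl ester | COC(=O)[C@@H](C)C[C@@H](C)CCCCC(=O)CCC[C@@H](CC)/C=C/C=C(\CO[Si](C)(C)C(C)(C)C)CC[C@H]1OC(C)(C)O[C@H]1C[C@H](O[Si](CC)(CC)CC)CNC(=O)[C@H](CCC)OC(=O)CCl
F2 | step 20 | hydroxy amide seco acid: C24 N-[(2S)-2-hydroxypentanoyl] amide, C1 carboxylic acid | OC(=O)[C@@H](C)C[C@@H](C)CCCCC(=O)CCC[C@@H](CC)/C=C/C=C(\CO[Si](C)(C)C(C)(C)C)CC[C@H]1OC(C)(C)O[C@H]1C[C@H](O[Si](CC)(CC)CC)CNC(=O)[C@H](CCC)O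
F3 | step 12 | [(4R,5S)-5-allyl-2,2-dimethyl-1,3-dioxolan-4-yl]methanol | OC[C@H]1OC(C)(C)O[C@H]1CC=C
F4 | step 12 | {(4R,5S)-2,2-dimethyl-5-[(S)-oxiran-2-ylmethyl]-1,3-dioxolan-4-yl}methanol | OC[C@H]1OC(C)(C)O[C@H]1C[C@H]2CO2
F5 | step 7 | methyl (2S,4R)-2,4-dimethyl-5-oxopentanoate | COC(=O)[C@@H](C)C[C@@H](C)C=O
F6 | step 7 | (4Z,6R,8S)-9-methoxy-6,8-dimethyl-9-oxonon-4-enoic acid | COC(=O)[C@@H](C)C[C@@H](C)/C=C\CCC(=O)O
F7 | step 7 | (6S,8S)-9-methoxy-6,8-dimethyl-9-oxononanoic acid | COC(=O)[C@@H](C)C[C@@H](C)CCCCC(=O)O
F8 | step 7 | methyl (2S,4S)-9-chloro-2,4-dimethyl-9-oxononanoate | COC(=O)[C@@H](C)C[C@@H](C)CCCCC(=O)Cl
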